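**Plan**

1. Retrosynthesis: after removal of two MOM ethers and one acetate, the pyranone ring is cut at O1–C8a and at C4–C4a. This leaves the A ring as the benzyne C4a≡C8a and the atoms O1–C2–C3–C4 as a 4-aryloxetan-2-one that already carries the B ring and C2.
2. Enabling feature: O1 and the C4 acyl carbon sit on neighbouring A-ring carbons, so the C ring is a β-lactone with two arene carbons inserted into its acyl–oxygen bond. The C5 oxygen next to C4a steers the aryne addition, and the prenyl carbon C6 lies para to C8a, on the symmetry axis of a phloroglucinol.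
3. Forward, A ring: phloroglucinol → bis-MOM ether → lithiation/prenylation between the two MOM groups → ortho-bromination → o-silylaryl triflate 9.
4. Forward, B ring: vanillin acetate + ketene → (S)-β-lactone 11 by catalytic asymmetric [2+2]; the four-membered ring is made first, both arenes are bought.
5. Union: a fluoride-triggered aryne/β-lactone ring expansion (four- to six-membered) gives chromanone 13; acid methanolysis frees the three phenols.
6. Stereochemistry: C2 is set once, in the alkaloid-catalysed cycloaddition, and its bonds to O1, C3 and the aryl group are never broken afterwards.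

Key step: step 8

Remark: O-trimethylsilylquinidine is assumed to give the 4S lactone (the pseudoenantiomeric O-trimethylsilylquinine gives the antipode); the sense is to be confirmed once on 11 by correlation with the hydroxy acid F6 of the fallback, and the alkaloid exchanged if needed.

**Route**

Step 1
Reactants: 1 phloroglucinol (benzene-1,3,5-triol)
Product: 2 3,5-bis(methoxymethoxy)phenol
Conditions: MOMCl (2.0 equiv), iPr2NEt (2.2 equiv), DMF, 0 °C → rt; chromatography, mono- and tris-ethers recycled
Reagents that add atoms: chloromethyl methyl ether, COCCl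
Why: O-alkylation (Williamson type) of a C3-symmetric triphenol is statistical only in degree, not in position, so the bis-ether is a single compound and under- and over-alkylated material can be returned to 1.

Step 2
Reactants: 2 3,5-bis(methoxymethoxy)phenol
Product: 3 [3,5-bis(methoxymethoxy)phenoxy]triisopropylsilane
Conditions: TIPSCl, imidazole, DMF, rt
Reagents that add atoms: triisopropylsilyl chloride, CC(C)[Si](Cl)(C(C)C)C(C)C
Why: Silylation with a bulky, non-coordinating TIPS group masks the acidic OH and leaves the carbon between the two MOM ethers as the only doubly activated site for lithiation.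

Step 3
Reactants: 3 [3,5-bis(methoxymethoxy)phenoxy]triisopropylsilane
Product: 4 [3,5-bis(methoxymethoxy)-4-(3-methylbut-2-en-1-yl)phenoxy]triisopropylsilane
Conditions: n-BuLi (1.1 equiv), THF, 0 °C; then CuI (10 mol%), prenyl bromide, −78 °C → rt
Reagents that add atoms: prenyl bromide (1-bromo-3-methylbut-2-ene), CC(C)=CCBr
Why: Directed ortho-metalation occurs at the carbon flanked by both chelating MOM ethers, and the copper-assisted aryl nucleophile displaces bromide from prenyl bromide in SN2 fashion, which places the prenyl group on the symmetry axis, para to the oxygen that later becomes the triflate.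

Step 4
Reactants: 4 [3,5-bis(methoxymethoxy)-4-(3-methylbut-2-en-1-yl)phenoxy]triisopropylsilane
Product: 5 3,5-bis(methoxymethoxy)-4-(3-methylbut-2-en-1-yl)phenol
Conditions: TBAF (1.1 equiv), AcOH (1.1 equiv), THF, 0 °C
Reagents that add atoms: none
Why: Fluoride cleaves the aryl O–Si bond (buffered with acetic acid so that the phenoxide is protonated at once) while the MOM ethers and the alkene are inert.

Step 5
Reactants: 5 3,5-bis(methoxymethoxy)-4-(3-methylbut-2-en-1-yl)phenol
Product: 6 2-bromo-3,5-bis(methoxymethoxy)-4-(3-methylbut-2-en-1-yl)phenol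
Conditions: NBS (1.0 equiv), CH2Cl2, −78 °C
Reagents that add atoms: N-bromosuccinimide, O=C1CCC(=O)N1Br
Why: Electrophilic aromatic bromination of the very electron-rich phenol goes ortho to OH (both ortho positions are equivalent, para is blocked), and at −78 °C without an added nucleophile the trisubstituted alkene should not compete.

Step 6
Reactants: 6 2-bromo-3,5-bis(methoxymethoxy)-4-(3-methylbut-2-en-1-yl)phenol
Product: 9 3,5-bis(methoxymethoxy)-4-(3-methylbut-2-en-1-yl)-2-(trimethylsilyl)phenyl trifluoromethanesulfonate, via aryl trimethylsilyl ether 7 (not isolated), via lithium 2-silylphenoxide 8 (not isolated)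
Conditions: HMDS, THF, 65 °C, then evaporation; n-BuLi (1.1 equiv), THF, −90 → −78 °C; Tf2O, −78 → 0 °C
Reagents that add atoms: hexamethyldisilazane, C[Si](C)(C)N[Si](C)(C)C; trifluoromethanesulfonic anhydride, O=S(=O)(OS(=O)(=O)C(F)(F)F)C(F)(F)F
Why: O-silylation, bromine–lithium exchange and 1,3-retro-Brook (O→C) silyl migration give the ortho-silyl phenoxide, which is trapped as the triflate, the standard entry to fluoride-triggered aryne precursors.

Step 7
Reactants: 10 4-formyl-2-methoxyphenyl acetate (vanillin acetate)
Product: 11 2-methoxy-4-[(2S)-4-oxooxetan-2-yl]phenyl acetate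
Conditions: AcCl (slow addition), iPr2NEt, O-trimethylsilylquinidine (10 mol%), LiClO4, CH2Cl2/Et2O, −78 → −40 °C
Reagents that add atoms: acetyl chloride, CC(Cl)=O
Why: Ketene formed from acetyl chloride is bound by the alkaloid as a chiral ammonium enolate that adds to the lithium-activated aldehyde and closes to the β-lactone (catalytic asymmetric ketene–aldehyde [2+2] cycloaddition); the catalyst selects the aldehyde face and so sets the lactone C4 (later C2) as S, and the acetoxy group keeps the aryl group electron-poor enough for the lactone to resist loss of CO2.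

Step 8
Reactants: 9 3,5-bis(methoxymethoxy)-4-(3-methylbut-2-en-1-yl)-2-(trimethylsilyl)phenyl trifluoromethanesulfonate; 11 2-methoxy-4-[(2S)-4-oxooxetan-2-yl]phenyl acetate
Product: 13 (2S)-2-(4-acetoxy-3-methoxyphenyl)-5,7-bis(methoxymethoxy)-6-(3-methylbut-2-en-1-yl)chroman-4-one, via benzyne 12 (not isolated)
Conditions: CsF (3 equiv), MeCN/PhMe (1:1), 23 °C; 9 added over several hours to 11 (1.5 equiv)
Reagents that add atoms: none
Why: Proposed new method: fluoride unmasks benzyne 12 from 9, and the strained lactone, whose ring oxygen is ether-like and whose acyl carbon is unusually electrophilic because ester resonance is weak in the four-membered ring, adds through that oxygen (directly, or after reversible fluoride opening to the alkoxide/acyl fluoride) to the aryne carbon remote from the neighbouring MOM-oxygen; the aryl anion formed ortho to the new C–O bond then attacks the acyl carbon and the acyl–oxygen bond breaks, so that C4a≡C8a is inserted into the O–C(=O) σ-bond and the oxetanone becomes the pyranone, driven by release of the four-ring strain. The closest known reaction types are the aryne insertion into the N–C(=O) bond of β-lactams (to 2,3-dihydroquinolin-4-ones), the C–O insertion of carboxylic acids into arynes, and the aryne annulation of salicylates to xanthones. The six-membered ring arises by ring expansion, through fragmentation of a transient 4-exo-trig adduct of the aryl anion with the acyl carbon (or, on the relay path, by 6-exo-trig acyl substitution at the acyl fluoride). No new stereocentre is formed: C2 is the lactone C4, whose bonds to O, CH2 and aryl are not broken, so the S configuration is carried over with retention. The step needs regioselectivity (O at C8a, acyl at C4a), which the MOM-oxygen next to the aryne secures through the usual distortion and inductive control of 3-alkoxyarynes. It also needs the benzylic C–O bond to resist ionisation, for which the B ring carries the electron-withdrawing acetate instead of an alkyl ether.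

Step 9
Reactants: 13 (2S)-2-(4-acetoxy-3-methoxyphenyl)-5,7-bis(methoxymethoxy)-6-(3-methylbut-2-en-1-yl)chroman-4-one
Product: 14 (2S)-5,7-dihydroxy-2-(4-hydroxy-3-methoxyphenyl)-6-(3-methylbut-2-en-1-yl)chroman-4-one
Conditions: HCl (3 M in MeOH), MeOH, 40 °C, stopped at full conversion
Reagents that add atoms: none
Why: Acid-catalysed acetal exchange with methanol removes both MOM ethers as dimethoxymethane and transesterifies the aryl acetate, while C2, which is labile mainly through base-induced ring opening, should be untouched under mild acid.

**Compound list**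

1 | phloroglucinol (benzene-1,3,5-triol) | Oc1cc(O)cc(O)c1 | starting material
2 | 3,5-bis(methoxymethoxy)phenol | COCOc1cc(O)cc(OCOC)c1 | intermediate
3 | [3,5-bis(methoxymethoxy)phenoxy]triisopropylsilane | COCOc1cc(O[Si](C(C)C)(C(C)C)C(C)C)cc(OCOC)c1 | intermediate
4 | [3,5-bis(methoxymethoxy)-4-(3-methylbut-2-en-1-yl)phenoxy]triisopropylsilane | COCOc1cc(O[Si](C(C)C)(C(C)C)C(C)C)cc(OCOC)c1CC=C(C)C | intermediate
5 | 3,5-bis(methoxymethoxy)-4-(3-methylbut-2-en-1-yl)phenol | COCOc1cc(O)cc(OCOC)c1CC=C(C)C | intermediate
6 | 2-bromo-3,5-bis(methoxymethoxy)-4-(3-methylbut-2-en-1-yl)phenol | COCOc1cc(O)c(Br)c(OCOC)c1CC=C(C)C | intermediate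
7 | [2-bromo-3,5-bis(methoxymethoxy)-4-(3-methylbut-2-en-1-yl)phenoxy]trimethylsilane | COCOc1cc(O[Si](C)(C)C)c(Br)c(OCOC)c1CC=C(C)C | intermediate
8 | lithium 3,5-bis(methoxymethoxy)-4-(3-methylbut-2-en-1-yl)-2-(trimethylsilyl)phenolate | [Li+].[O-]c1cc(OCOC)c(CC=C(C)C)c(OCOC)c1[Si](C)(C)C | intermediate
9 | 3,5-bis(methoxymethoxy)-4-(3-methylbut-2-en-1-yl)-2-(trimethylsilyl)phenyl trifluoromethanesulfonate | COCOc1cc(OS(=O)(=O)C(F)(F)F)c([Si](C)(C)C)c(OCOC)c1CC=C(C)C | intermediate
10 | 4-formyl-2-methoxyphenyl acetate (vanillin acetate) | COc1cc(C=O)ccc1OC(C)=O | starting material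
11 | 2-methoxy-4-[(2S)-4-oxooxetan-2-yl]phenyl acetate | COc1cc([C@@H]2CC(=O)O2)ccc1OC(C)=O | intermediate
12 | 3,5-bis(methoxymethoxy)-4-(3-methylbut-2-en-1-yl)benzyne (1,2-didehydrobenzene) | COCOC1=C(CC=C(C)C)C(OCOC)=CC#C1 | intermediate
13 | (2S)-2-(4-acetoxy-3-methoxyphenyl)-5,7-bis(methoxymethoxy)-6-(3-methylbut-2-en-1-yl)chroman-4-one | COc1cc([C@@H]2CC(=O)c3c(cc(OCOC)c(CC=C(C)C)c3OCOC)O2)ccc1OC(C)=O | intermediate
14 | (2S)-5,7-dihydroxy-2-(4-hydroxy-3-methoxyphenyl)-6-(3-methylbut-2-en-1-yl)chroman-4-one | COc1cc([C@@H]2CC(=O)c3c(cc(O)c(CC=C(C)C)c3O)O2)ccc1O | target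

**Step count**

Total steps: 9. Longest linear sequence: 8 steps (steps 1–6, 8, 9 from phloroglucinol); the β-lactone branch is one step.

**Steps most likely to fail**

Step 8 (Proposed new method). The neutral lactone oxygen may be too weak a nucleophile, so that the aryne is consumed by fluoride, triflate or self-condensation first. Fluoride may also cleave the aryl acetate or open the lactone irreversibly at the benzylic carbon. Heterolysis of the benzylic C–O bond in the O-arylated intermediate would erode the configuration.

Fallback, known chemistry only, setting out from bromophenol 6 and returning at 13: 6 is converted into its dianion (n-BuLi, 2.2 equiv, THF, −78 °C; phenoxide formation, then bromine–lithium exchange) and acylated with N-methoxy-N-methylacetamide to give 1-[6-hydroxy-2,4-bis(methoxymethoxy)-3-(3-methylbut-2-en-1-yl)phenyl]ethan-1-one F1. Condensation with DMF dimethyl acetal (toluene, 90 °C) gives the enaminone (E)-3-(dimethylamino)-1-[6-hydroxy-2,4-bis(methoxymethoxy)-3-(3-methylbut-2-en-1-yl)phenyl]prop-2-en-1-one F2. F2 closes on silica gel or with a trace of pyridinium tosylate to 5,7-bis(methoxymethoxy)-6-(3-methylbut-2-en-1-yl)-4H-chromen-4-one F3. Palladium-catalysed asymmetric conjugate addition of (4-acetoxy-3-methoxyphenyl)boronic acid to F3 (Pd(OCOCF3)2, tert-butyl pyridine-oxazoline ligand of the enantiomeric series that delivers 2S, NH4PF6, water, 1,2-dichloroethane, 60 °C, no base) should then give 13. In this fallback the stereocentre comes from the ligand and no ring expansion is used.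

Step 7. With an aromatic aldehyde, turnover and facial selectivity may be poor, ketene dimerisation may outrun the cycloaddition, and the aryl lactone may lose CO2 on isolation.

Fallback, setting out from 10 and returning at 11: Roskamp homologation of 10 with tert-butyl diazoacetate (SnCl2 cat., CH2Cl2) gives tert-butyl 3-(4-acetoxy-3-methoxyphenyl)-3-oxopropanoate F4. Noyori asymmetric hydrogenation (Ru–(R)-BINAP, H2, which for β-aryl β-keto esters should deliver the S carbinol) gives tert-butyl (3S)-3-(4-acetoxy-3-methoxyphenyl)-3-hydroxypropanoate F5. Cleavage of the tert-butyl ester with trifluoroacetic acid (CH2Cl2, 0 °C) gives (3S)-3-(4-acetoxy-3-methoxyphenyl)-3-hydroxypropanoic acid F6. Lactonisation by carboxyl activation (benzenesulfonyl chloride, pyridine, 0 °C), which leaves the carbinol configuration untouched, closes F6 to 11.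

Step 9. Acid may promote cyclisation of the prenyl group onto a neighbouring phenol (chroman formation) or hydration of the alkene. Acid-catalysed ring opening to the chalcone, with loss of configuration, may also compete with acetal cleavage.

Fallback, setting out from 13 and returning at 14, in two orthogonal non-protic stages instead of one Brønsted-acid solvolysis: the MOM ethers are removed by Lewis acid/thiol acetal transfer (ZnBr2, n-PrSH, CH2Cl2, 0 °C, minutes) to give (2S)-2-(4-acetoxy-3-methoxyphenyl)-5,7-dihydroxy-6-(3-methylbut-2-en-1-yl)chroman-4-one F7. The aryl acetate of F7 is then cleaved by lipase-catalysed transesterification (Candida antarctica lipase B, n-butanol, MTBE, 40 °C) at neutral pH to give 14.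

**Further compounds**

F1 | step 8 | 1-[6-hydroxy-2,4-bis(methoxymethoxy)-3-(3-methylbut-2-en-1-yl)phenyl]ethan-1-one | CC(=O)c1c(O)cc(OCOC)c(CC=C(C)C)c1OCOC
F2 | step 8 | (E)-3-(dimethylamino)-1-[6-hydroxy-2,4-bis(methoxymethoxy)-3-(3-methylbut-2-en-1-yl)phenyl]prop-2-en-1-one | CN(C)/C=C/C(=O)c1c(O)cc(OCOC)c(CC=C(C)C)c1OCOC
F3 | step 8 | 5,7-bis(methoxymethoxy)-6-(3-methylbut-2-en-1-yl)-4H-chromen-4-one | O=c1ccoc2cc(OCOC)c(CC=C(C)C)c(OCOC)c12
F4 | step 7 | tert-butyl 3-(4-acetoxy-3-methoxyphenyl)-3-oxopropanoate | COc1cc(C(=O)CC(=O)OC(C)(C)C)ccc1OC(C)=O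
F5 | step 7 | tert-butyl (3S)-3-(4-acetoxy-3-methoxyphenyl)-3-hydroxypropanoate | COc1cc([C@@H](O)CC(=O)OC(C)(C)C)ccc1OC(C)=O
F6 | step 7 | (3S)-3-(4-acetoxy-3-methoxyphenyl)-3-hydroxypropanoic acid | COc1cc([C@@H](O)CC(=O)O)ccc1OC(C)=O
F7 | step 9 | (2S)-2-(4-acetoxy-3-methoxyphenyl)-5,7-dihydroxy-6-(3-methylbut-2-en-1-yl)chroman-4-one | COc1cc([C@@H]2CC(=O)c3c(cc(O)c(CC=C(C)C)c3O)O2)ccc1OC(C)=O
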